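Friday's flask held 0.500 of Saturday's catalyst, yet it gave 0.628 of Saturday's target. We want to know what feeding does at this catalyst life, so that mismatch has to be cleared first.

the same everywhere: impurity 0.32 mM

| flask | starting material | reagent | second substrate | free catalyst | remark | time |
|---|---|---|---|---|---|---|
| Saturday's | 0.050 M | 0.80 equiv | 0.20 equiv | 5 mol% | run made earlier |  |
| Friday's | 0.050 M | 0.80 equiv | 0.20 equiv | 2.5 mol% | run made earlier |  |
| Tuesday's | 0.050 M | 0.80 equiv | 0.20 equiv | 3.8 mol% | run made earlier |  |
| red | 0.050 M (fed, over 25 min) | 0.800 equiv | 0.200 equiv | 5 mol% | all else is in the flask from the start; the feed brings no volume worth counting | 2.0 h |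
| green | 0.050 M | 0.800 equiv (fed, over 25 min) | 0.200 equiv | 5 mol% | all else is in the flask from the start; the feed brings no volume worth counting | 2.0 h |
| blue | 0.050 M | 0.800 equiv | 0.200 equiv | 5 mol% | everything together at the start | 2.0 h |

| run | time / min | target / % | starting material / % |
|---|---|---|---|
| Saturday's | 4.00 | 16.9 | 82.9 |
| Saturday's | 12.0 | 29.3 | 70.8 |
| Saturday's | 20.0 | 33.1 | 66.5 |
| Saturday's | 30.0 | 35.8 | 63.9 |
| Saturday's | 40.0 | 37.2 | 63.1 |
| Saturday's | 60.0 | 37.2 | 62.8 |
| Saturday's | 80.0 | 37.6 | 62.4 |
| Friday's | 8.00 | 13.5 | 86.8 |
| Friday's | 12.0 | 16.4 | 83.3 |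
| Friday's | 20.0 | 20.0 | 80.0 |
| Friday's | 25.0 | 21.9 | 78.9 |
| Friday's | 40.0 | 23.0 | 77.4 |
| Friday's | 60.0 | 23.6 | 77.2 |
| Friday's | 90.0 | 23.0 | 75.9 |
| Tuesday's | 5.00 | 14.9 | 84.2 |
| Tuesday's | 15.0 | 26.2 | 74.1 |
| Tuesday's | 25.0 | 29.3 | 70.7 |
| Tuesday's | 40.0 | 31.3 | 68.9 |
| Tuesday's | 60.0 | 31.8 | 68.0 |
| Tuesday's | 80.0 | 31.7 | 68.2 |
| Tuesday's | 90.0 | 31.7 | 67.6 |

(each reading ± 0.3 percentage points)

* the best flask by amount of target, in percent of the starting material charged; "all alike" if 1.5 percentage points covers them all (red / green / blue / all alike)
* amount of target at the end, in percent of the starting material charged, red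
* amount of target at the end, in percent of the starting material charged, green
* amount of target at the end, in percent of the starting material charged, blue

Saturday's target stops near 37.6% with 62.4% of the starting material still there, so the catalyst must be failing. We reckon the target as catalyst times mean starting material times mean reagent, replacing each falling curve by the mean of its two ends. In equivalents that product is 0.497 on Saturday and 0.602 on Friday. Friday's flask stays fuller, so each unit of catalyst makes more there. The predicted ratio is 0.605, which is 0.0224 under the reading, so the means serve.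

Next we need the catalyst lifetime τ, the time in which the gap to the final target shrinks by the factor e. Saturday's gap between 12.0 min and 30.0 min gives τ = 11.8 min.

In a fed flask the fed material rises steadily over the feed time, while the catalyst fades. Averaged over the catalyst's life, the flask is only φ = 0.415 full. Red and green therefore act like a catalyst loading of 2.07% on the starting material. Scaling from Friday, our reckoning gives 19.6% for each, and blue repeats Saturday.

The forecast said blue, with 19.4% for red, 19.1% for green and 37.5% for blue, since “feeding wastes its short life”.

The flasks gave 22.2% in red, 20.7% in green and 37.7% in blue, so blue leads and the forecast held.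

    starting material + reagent + free catalyst → free catalyst + target (k = 15.0 L² mol⁻² s⁻¹)
    second substrate + reagent + free catalyst → free catalyst + second product (k = 290 L² mol⁻² s⁻¹)
    free catalyst + impurity → spent catalyst A (k = 280 L mol⁻¹ s⁻¹)
    free catalyst → spent catalyst B (k = 0.00130 s⁻¹)

The feed lasts 2.12 lifetimes τ as read from Saturday's run. At the end of the feed, free catalyst stood at 12.4% in red and 12.4% in green, with spent catalyst A at 12.8% and spent catalyst B at 74.8% in red.

The earlier runs and the new flask are simulated on assumed constants.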